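**Retrosynthetic overview**

1. Carotenoid numbering is used (ring: C1 gem-dimethyl carbon, C3 carbinol, C5 methyl-bearing O-carbon, C6 ring-fusion alkene carbon; C7 =CH, C8 O–CH; chain C9 to C8′). The C11=C12 bond is cut (Wittig) into furanoid C15 enal 16 and C15 phosphonium ester 21, made from C10 dialdehyde 17 and C5 phosphonate 18; C8′ is carried as ester, then alcohol, then aldehyde.
2. The dihydrofuran ring (O–C8–C7=C6–C5) is closed last, by gold-catalysed 5-endo cyclisation of α-hydroxy allene 14, which turns the allene axis into the C8 centre. The allene comes from alkynyl epoxide 12 by anti SN2′ hydrogenolysis, and the epoxide (a temporary ring) from C3–OH-directed epoxidation of enyne 11, so the stereochemical relay is C3 → C5/C6 → axis → C8.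
3. The six-membered ring is made first, in the key step: C3–C4 and C5–C6 both form when acetone (which becomes C4, C5 and the C5 methyl) is stitched into 3,3-dimethylpentanedial 3 by a D-proline domino aldol/aldol condensation, giving enal 7 with C3 set. C7 is carried at the aldehyde level and later becomes the alkyne carbon and finally the ring =CH.
4. Enabling feature: in the six-membered ring the hydroxylated C3 and the oxygenated C5 are 1,3-related across the C4 methylene, and C5–C6 lies next to C7, so with C7 as CHO both bonds are aldol bonds of one acetone unit. The quaternary C1 makes the two formyl arms of 3 equivalent and rules out ring aldolisation of 3 itself.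
5. Ring order: carbocycle (step 3), oxirane (step 7, opened in step 8), dihydrofuran (step 10).

Key step: step 3

Remark: 17 and 18 are taken as catalogue building blocks.

**Route**

Step 1
Reactants: 1 3,3-dimethylglutaric anhydride (4,4-dimethyloxane-2,6-dione)
Product: 2 3,3-dimethylpentane-1,5-diol
Conditions: LiAlH4 (2.5 equiv), THF, 0 °C to reflux; aqueous NaOH work-up
Reagents that add atoms: none
Why: LiAlH4 reduces both acyl carbons of the cyclic anhydride to primary alcohols (hydride reduction of a carboxylic anhydride); no stereocentre is formed.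

Step 2
Reactants: 2 3,3-dimethylpentane-1,5-diol
Product: 3 3,3-dimethylpentanedial
Conditions: (COCl)2, DMSO, CH2Cl2, −78 °C; then Et3N, −78 °C to 0 °C; used crude
Reagents that add atoms: none
Why: Swern oxidation should stop cleanly at the dialdehyde, which is used at once because 1,5-dialdehydes hydrate and oligomerise on storage; no stereocentre is formed.

Step 3
Reactants: 3 3,3-dimethylpentanedial; 4 acetone
Product: 7 (4S)-4-hydroxy-2,6,6-trimethylcyclohex-1-ene-1-carbaldehyde, via keto aldehyde 5 (not isolated), via ring aldol 6 (not isolated)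
Conditions: D-proline (30 mol %), acetone (10 equiv), DMSO, 4 °C to 20 °C, then 40 °C until 6 is consumed
Reagents that add atoms: none
Why: The D-proline enamine of acetone should add to one formyl group of 3 through the hydrogen-bonded enamine/carboxylic acid transition state to give 5 (C3–C4); the catalyst then converts the remaining formyl arm into its enamine, which closes onto the methyl ketone to give 6 (C5–C6), and amine-assisted loss of water gives the conjugated enal 7 irreversibly. The closest known reaction types are the proline-catalysed intermolecular aldol of acetone with α-unbranched aldehydes and the amine-catalysed enolexo aldol condensation of oxo-aldehydes to cycloalkene carbaldehydes. The six-membered ring closes by a 6-(enolexo)-exo-trig aldol addition. The only surviving stereocentre, C3, is set in the first event by the catalyst (the D series is chosen because L-proline gives the opposite, S-configured β-hydroxy ketone from α-unbranched aldehydes), and the transient centres C5 and C6 of 6 are erased by the dehydration. The step needs cross- rather than homo-aldol, single rather than double acetone addition, and closure through the aldehyde enamine: the quaternary C1 makes the two formyl groups equivalent, allows 3 to aldolise onto itself only through a four-membered ring and slows its self-condensation, secondary amines condense with the aldehyde of 5 in preference to its ketone, and the hindered tetrasubstituted enal 7 should be inert to further aldol chemistry.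

Step 4
Reactants: 7 (4S)-4-hydroxy-2,6,6-trimethylcyclohex-1-ene-1-carbaldehyde
Product: 8 (1S)-4-ethynyl-3,5,5-trimethylcyclohex-3-en-1-ol
Conditions: dimethyl (1-diazo-2-oxopropyl)phosphonate (1.5 equiv), K2CO3 (2.5 equiv), MeOH, 0 °C to 20 °C
Reagents that add atoms: dimethyl (1-diazo-2-oxopropyl)phosphonate, CC(=O)C(=[N+]=[N-])P(=O)(OC)OC
Why: Seyferth–Gilbert homologation in its Ohira–Bestmann form should convert the non-enolisable, hindered enal into the terminal alkyne under K2CO3/MeOH, conditions that leave the free C3 alcohol and its configuration untouched.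

Step 5
Reactants: 9 ethyl acetoacetate
Product: 10 ethyl (2E)-3-{[(trifluoromethyl)sulfonyl]oxy}but-2-enoate
Conditions: Tf2O, aqueous Me4NOH, hexane, 5 °C
Reagents that add atoms: trifluoromethanesulfonic anhydride, O=S(=O)(OS(=O)(=O)C(F)(F)F)C(F)(F)F
Why: O-triflation of the non-chelated tetramethylammonium enolate of the β-keto ester should give the (E)-enol triflate (a lithium chelate would give Z), which fixes the future C9=C10 geometry.

Step 6
Reactants: 8 (1S)-4-ethynyl-3,5,5-trimethylcyclohex-3-en-1-ol; 10 ethyl (2E)-3-{[(trifluoromethyl)sulfonyl]oxy}but-2-enoate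
Product: 11 ethyl (2E)-5-[(4S)-4-hydroxy-2,6,6-trimethylcyclohex-1-en-1-yl]-3-methylpent-2-en-4-ynoate
Conditions: Pd(PPh3)4 (3 mol %), CuI (6 mol %), Et3N, THF, 20 °C
Reagents that add atoms: none
Why: Sonogashira coupling of the terminal alkyne with the enol triflate forms C8–C9 with retention of the (E) geometry and tolerates the free alcohol; no stereocentre is touched.

Step 7
Reactants: 11 ethyl (2E)-5-[(4S)-4-hydroxy-2,6,6-trimethylcyclohex-1-en-1-yl]-3-methylpent-2-en-4-ynoate
Product: 12 ethyl (2E)-5-[(1R,4R,6R)-4-hydroxy-2,2,6-trimethyl-7-oxabicyclo[4.1.0]heptan-1-yl]-3-methylpent-2-en-4-ynoate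
Conditions: VO(acac)2 (5 mol %), t-BuOOH (1.5 equiv), toluene, 0 °C to 20 °C
Reagents that add atoms: tert-butyl hydroperoxide, CC(C)(C)OO
Why: Hydroxyl-directed epoxidation, with the vanadium peroxide bound to the homoallylic C3–OH, should deliver oxygen to the C5=C6 face syn to that hydroxyl and so set C5 and C6 (oxygen cis to C3–OH), while the electron-poor C9=C10 alkene and the alkyne are left alone.

Step 8
Reactants: 12 ethyl (2E)-5-[(1R,4R,6R)-4-hydroxy-2,2,6-trimethyl-7-oxabicyclo[4.1.0]heptan-1-yl]-3-methylpent-2-en-4-ynoate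
Product: 13 ethyl (2E)-5-[(2R,4R)-2,4-dihydroxy-2,6,6-trimethylcyclohexylidene]-3-methylpenta-2,4-dienoate (allene axis aS)
Conditions: Pd2(dba)3·CHCl3 (2.5 mol %), PBu3 (10 mol %), HCO2NH4 (3 equiv), THF, 20 °C
Reagents that add atoms: none
Why: In this palladium-catalysed formate hydrogenolysis of a propargylic C–O electrophile, anti SN2′ oxidative addition opens the epoxide at C6 and, after decarboxylation of the palladium formate, hydride passes to C8 with retention at palladium, so H8 should end anti to the retained C5 oxygen and the epoxide configuration becomes the allene axis; an aluminium hydride is avoided here because oxygen-bound aluminium would deliver hydride syn.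

Step 9
Reactants: 13 ethyl (2E)-5-[(2R,4R)-2,4-dihydroxy-2,6,6-trimethylcyclohexylidene]-3-methylpenta-2,4-dienoate (allene axis aS)
Product: 14 (1R,3R)-4-[(3E)-5-hydroxy-3-methylpenta-1,3-dien-1-ylidene]-3,5,5-trimethylcyclohexane-1,3-diol (allene axis aS)
Conditions: diisobutylaluminium hydride (5 equiv), CH2Cl2, −78 °C; aqueous potassium sodium tartrate work-up
Reagents that add atoms: none
Why: Diisobutylaluminium hydride reduces the conjugated ester 1,2 to the primary allylic alcohol at −78 °C; the allene axis and both carbinol centres are not affected.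

Step 10
Reactants: 14 (1R,3R)-4-[(3E)-5-hydroxy-3-methylpenta-1,3-dien-1-ylidene]-3,5,5-trimethylcyclohexane-1,3-diol (allene axis aS)
Product: 15 (2E)-3-[(2R,6R,7aR)-6-hydroxy-4,4,7a-trimethyl-2,4,5,6,7,7a-hexahydro-1-benzofuran-2-yl]but-2-en-1-ol
Conditions: AuCl3 (2 mol %), THF, 20 °C
Reagents that add atoms: none
Why: In this gold-catalysed 5-endo cycloisomerisation of an α-hydroxy allene to a 2,5-dihydrofuran, gold activates the C7=C8 π bond, the C5 hydroxyl adds to C8 in the plane of the C6 substituents and protodeauration puts H on C7, so the allene axis should be transferred to the C8 centre (C9 on the face of C4, opposite the C5 methyl); the (E)-C9=C10 geometry keeps the primary hydroxyl out of reach of C8.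

Step 11
Reactants: 15 (2E)-3-[(2R,6R,7aR)-6-hydroxy-4,4,7a-trimethyl-2,4,5,6,7,7a-hexahydro-1-benzofuran-2-yl]but-2-en-1-ol
Product: 16 (2E)-3-[(2R,6R,7aR)-6-hydroxy-4,4,7a-trimethyl-2,4,5,6,7,7a-hexahydro-1-benzofuran-2-yl]but-2-enal
Conditions: MnO2 (15 equiv), CH2Cl2, 20 °C
Reagents that add atoms: none
Why: Activated MnO2 oxidises the primary allylic alcohol chemoselectively under neutral conditions and should leave the saturated secondary C3 alcohol and the acid-sensitive bis-allylic ether untouched.

Step 12
Reactants: 17 (2E,4E,6E)-2,7-dimethylocta-2,4,6-trienedial (3 equiv); 18 ethyl (2E)-4-(diethoxyphosphoryl)-2-methylbut-2-enoate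
Product: 19 ethyl (2E,4E,6E,8E,10E)-2,6,11-trimethyl-12-oxododeca-2,4,6,8,10-pentaenoate
Conditions: NaOEt (1.0 equiv), EtOH/THF, 0 °C; excess 17 recovered
Reagents that add atoms: none
Why: Horner–Wadsworth–Emmons olefination of one formyl group of the symmetrical dialdehyde (used in excess to hold the reaction at mono-olefination) by the ester-stabilised allylic phosphonate anion should give the (E)-configured C11′=C12′ alkene.

Step 13
Reactants: 19 ethyl (2E,4E,6E,8E,10E)-2,6,11-trimethyl-12-oxododeca-2,4,6,8,10-pentaenoate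
Product: 20 ethyl (2E,4E,6E,8E,10E)-12-hydroxy-2,6,11-trimethyldodeca-2,4,6,8,10-pentaenoate
Conditions: NaBH4 (0.5 equiv), EtOH/THF, 0 °C
Reagents that add atoms: none
Why: NaBH4 reduces the polyenal 1,2 to the allylic alcohol and leaves the conjugated ester untouched.

Step 14
Reactants: 20 ethyl (2E,4E,6E,8E,10E)-12-hydroxy-2,6,11-trimethyldodeca-2,4,6,8,10-pentaenoate
Product: 21 [(2E,4E,6E,8E,10E)-12-ethoxy-2,7,11-trimethyl-12-oxododeca-2,4,6,8,10-pentaen-1-yl]triphenylphosphonium bromide
Conditions: PPh3·HBr (1.05 equiv), EtOH/CH2Cl2, 20 °C, dark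
Reagents that add atoms: triphenylphosphonium bromide (PPh3·HBr), [Br-].[PH+](c1ccccc1)(c1ccccc1)c1ccccc1
Why: Triphenylphosphine hydrobromide converts the polyenyl allylic alcohol into the phosphonium salt by substitution at the terminal carbon (the standard preparation of carotenoid Wittig salts); this acidic step is kept on the fragment that carries no acid-labile ether.

Step 15
Reactants: 16 (2E)-3-[(2R,6R,7aR)-6-hydroxy-4,4,7a-trimethyl-2,4,5,6,7,7a-hexahydro-1-benzofuran-2-yl]but-2-enal; 21 [(2E,4E,6E,8E,10E)-12-ethoxy-2,7,11-trimethyl-12-oxododeca-2,4,6,8,10-pentaen-1-yl]triphenylphosphonium bromide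
Product: 22 ethyl (2E,4E,6E,8E,10E,12E,14E)-15-[(2R,6R,7aR)-6-hydroxy-4,4,7a-trimethyl-2,4,5,6,7,7a-hexahydro-1-benzofuran-2-yl]-2,6,11-trimethylhexadeca-2,4,6,8,10,12,14-heptaenoate
Conditions: NaOEt (1.1 equiv), EtOH/CH2Cl2, 0 °C to 20 °C, dark; then heptane, 80 °C
Reagents that add atoms: none
Why: Wittig olefination between the enal and the conjugated ylide forms C11=C12, and the unhindered new alkene is equilibrated thermally to E as is usual for carotenoid couplings; the basic, acid-free conditions should preserve C8, the bis-allylic ether and the free C3 alcohol.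

Step 16
Reactants: 22 ethyl (2E,4E,6E,8E,10E,12E,14E)-15-[(2R,6R,7aR)-6-hydroxy-4,4,7a-trimethyl-2,4,5,6,7,7a-hexahydro-1-benzofuran-2-yl]-2,6,11-trimethylhexadeca-2,4,6,8,10,12,14-heptaenoate
Product: 23 (2E,4E,6E,8E,10E,12E,14E)-15-[(2R,6R,7aR)-6-hydroxy-4,4,7a-trimethyl-2,4,5,6,7,7a-hexahydro-1-benzofuran-2-yl]-2,6,11-trimethylhexadeca-2,4,6,8,10,12,14-heptaen-1-ol
Conditions: diisobutylaluminium hydride (3.5 equiv), CH2Cl2, −78 °C; aqueous potassium sodium tartrate work-up
Reagents that add atoms: none
Why: Diisobutylaluminium hydride reduces the polyenoate 1,2 to the primary allylic alcohol at −78 °C and should not touch the dihydrofuran.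

Step 17
Reactants: 23 (2E,4E,6E,8E,10E,12E,14E)-15-[(2R,6R,7aR)-6-hydroxy-4,4,7a-trimethyl-2,4,5,6,7,7a-hexahydro-1-benzofuran-2-yl]-2,6,11-trimethylhexadeca-2,4,6,8,10,12,14-heptaen-1-ol
Product: 24 (2E,4E,6E,8E,10E,12E,14E)-15-[(2R,6R,7aR)-6-hydroxy-4,4,7a-trimethyl-2,4,5,6,7,7a-hexahydro-1-benzofuran-2-yl]-2,6,11-trimethylhexadeca-2,4,6,8,10,12,14-heptaenal (target)
Conditions: MnO2 (20 equiv), CH2Cl2, 20 °C, dark
Reagents that add atoms: none
Why: MnO2 oxidises only the primary polyenylic alcohol to the conjugated aldehyde and leaves the saturated secondary C3 alcohol and all stereocentres unchanged.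

**Compound list**

1 | 3,3-dimethylglutaric anhydride (4,4-dimethyloxane-2,6-dione) | O=C1CC(C)(C)CC(=O)O1 | starting material
2 | 3,3-dimethylpentane-1,5-diol | OCCC(C)(C)CCO | intermediate
3 | 3,3-dimethylpentanedial | O=CCC(C)(C)CC=O | intermediate
4 | acetone | CC(C)=O | starting material
5 | (5R)-5-hydroxy-3,3-dimethyl-7-oxooctanal (keto aldehyde) | CC(=O)C[C@H](O)CC(C)(C)CC=O | intermediate
6 | (4R)-2,4-dihydroxy-2,6,6-trimethylcyclohexane-1-carbaldehyde (ring aldol, epimers at C1 and C2) | CC1(O)C[C@H](O)CC(C)(C)C1C=O | intermediate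
7 | (4S)-4-hydroxy-2,6,6-trimethylcyclohex-1-ene-1-carbaldehyde | O=CC1=C(C)C[C@H](O)CC1(C)C | intermediate
8 | (1S)-4-ethynyl-3,5,5-trimethylcyclohex-3-en-1-ol | C#CC1=C(C)C[C@H](O)CC1(C)C | intermediate
9 | ethyl acetoacetate | CCOC(=O)CC(C)=O | starting material
10 | ethyl (2E)-3-{[(trifluoromethyl)sulfonyl]oxy}but-2-enoate | CCOC(=O)/C=C(/OS(=O)(=O)C(F)(F)F)C | intermediate
11 | ethyl (2E)-5-[(4S)-4-hydroxy-2,6,6-trimethylcyclohex-1-en-1-yl]-3-methylpent-2-en-4-ynoate | CCOC(=O)/C=C(C)/C#CC1=C(C)C[C@H](O)CC1(C)C | intermediate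
12 | ethyl (2E)-5-[(1R,4R,6R)-4-hydroxy-2,2,6-trimethyl-7-oxabicyclo[4.1.0]heptan-1-yl]-3-methylpent-2-en-4-ynoate | CCOC(=O)/C=C(C)/C#C[C@]12C(C)(C)C[C@@H](O)C[C@@]1(C)O2 | intermediate
13 | ethyl (2E)-5-[(2R,4R)-2,4-dihydroxy-2,6,6-trimethylcyclohexylidene]-3-methylpenta-2,4-dienoate (allene axis aS) | CCOC(=O)/C=C(C)/C([H])=[C@]=C1C(C)(C)C[C@@H](O)C[C@@]1(C)O | intermediate
14 | (1R,3R)-4-[(3E)-5-hydroxy-3-methylpenta-1,3-dien-1-ylidene]-3,5,5-trimethylcyclohexane-1,3-diol (allene axis aS) | OC/C=C(C)/C([H])=[C@]=C1C(C)(C)C[C@@H](O)C[C@@]1(C)O | intermediate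
15 | (2E)-3-[(2R,6R,7aR)-6-hydroxy-4,4,7a-trimethyl-2,4,5,6,7,7a-hexahydro-1-benzofuran-2-yl]but-2-en-1-ol | OC/C=C(\C)[C@H]1C=C2C(C)(C)C[C@@H](O)C[C@@]2(C)O1 | intermediate
16 | (2E)-3-[(2R,6R,7aR)-6-hydroxy-4,4,7a-trimethyl-2,4,5,6,7,7a-hexahydro-1-benzofuran-2-yl]but-2-enal | O=C/C=C(\C)[C@H]1C=C2C(C)(C)C[C@@H](O)C[C@@]2(C)O1 | intermediate
17 | (2E,4E,6E)-2,7-dimethylocta-2,4,6-trienedial | O=C/C(C)=C/C=C/C=C(\C)C=O | starting material
18 | ethyl (2E)-4-(diethoxyphosphoryl)-2-methylbut-2-enoate | CCOC(=O)/C(C)=C/CP(=O)(OCC)OCC | starting material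
19 | ethyl (2E,4E,6E,8E,10E)-2,6,11-trimethyl-12-oxododeca-2,4,6,8,10-pentaenoate | CCOC(=O)/C(C)=C/C=C/C(C)=C/C=C/C=C(\C)C=O | intermediate
20 | ethyl (2E,4E,6E,8E,10E)-12-hydroxy-2,6,11-trimethyldodeca-2,4,6,8,10-pentaenoate | CCOC(=O)/C(C)=C/C=C/C(C)=C/C=C/C=C(\C)CO | intermediate
21 | [(2E,4E,6E,8E,10E)-12-ethoxy-2,7,11-trimethyl-12-oxododeca-2,4,6,8,10-pentaen-1-yl]triphenylphosphonium bromide | CCOC(=O)/C(C)=C/C=C/C(C)=C/C=C/C=C(\C)C[P+](c1ccccc1)(c1ccccc1)c1ccccc1.[Br-] | intermediate
22 | ethyl (2E,4E,6E,8E,10E,12E,14E)-15-[(2R,6R,7aR)-6-hydroxy-4,4,7a-trimethyl-2,4,5,6,7,7a-hexahydro-1-benzofuran-2-yl]-2,6,11-trimethylhexadeca-2,4,6,8,10,12,14-heptaenoate | C\C(C(=O)OCC)=C/C=C/C(C)=C/C=C/C=C(C)/C=C/C=C(\C)[C@H]1C=C2C(C)(C)C[C@@H](O)C[C@@]2(C)O1 | intermediate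
23 | (2E,4E,6E,8E,10E,12E,14E)-15-[(2R,6R,7aR)-6-hydroxy-4,4,7a-trimethyl-2,4,5,6,7,7a-hexahydro-1-benzofuran-2-yl]-2,6,11-trimethylhexadeca-2,4,6,8,10,12,14-heptaen-1-ol | C\C(CO)=C/C=C/C(C)=C/C=C/C=C(C)/C=C/C=C(\C)[C@H]1C=C2C(C)(C)C[C@@H](O)C[C@@]2(C)O1 | intermediate
24 | (2E,4E,6E,8E,10E,12E,14E)-15-[(2R,6R,7aR)-6-hydroxy-4,4,7a-trimethyl-2,4,5,6,7,7a-hexahydro-1-benzofuran-2-yl]-2,6,11-trimethylhexadeca-2,4,6,8,10,12,14-heptaenal | C\C(C=O)=C/C=C/C(C)=C/C=C/C=C(C)/C=C/C=C(\C)[C@H]1C=C2C(C)(C)C[C@@H](O)C[C@@]2(C)O1 | target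

**Count and risks**

Total step count: 17. Longest linear sequence: 13 steps (1, 2, 3, 4, 6, 7, 8, 9, 10, 11, 15, 16, 17).

Steps most likely to fail:

1. Step 3 (key step). A second intermolecular acetone aldol at the free formyl arm may outrun the ring closure, the ring may close through the ketone enamine instead of the aldehyde enamine, or facial control in the first aldol may be too low. The fallback is stepwise and reagent-controlled. It sets out from 3, used in threefold excess, which is treated with B-methallyldiisopinocampheylborane (the antipode that leads to the 5S alcohol; Et2O, −78 °C, ethanolamine work-up) to give (5S)-5-hydroxy-3,3,7-trimethyloct-7-enal F1. Ozonolysis of its 1,1-disubstituted alkene (O3, CH2Cl2, −78 °C; Me2S) gives 5, and piperidinium acetate in benzene at 60 °C closes and dehydrates 5 to 7, where the route is rejoined.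

2. Step 8. Hydride may be transferred to C6 (giving the alkyne instead of the allene), or the anti sense may be lost through equilibration of the allenylpalladium species. The fallback replaces palladium oxidative addition by copper hydride hydrocupration of the alkyne followed by anti β-alkoxide elimination. It sets out from 12 with chloro[1,3-bis(2,6-diisopropylphenyl)imidazol-2-ylidene]copper (3 mol %), NaOt-Bu and polymethylhydrosiloxane in toluene at 0 °C, followed by NH4F in MeOH to cleave any silyl ethers, and comes back at 13. It makes no compound outside the list (F0).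

3. Step 10. Gold may epimerise the allene axis before ring closure, eroding the C8 configuration, or the vinyl allene and allylic alcohol may ionise or rearrange at the Lewis-acidic metal. The fallback sets out from 14 and uses a metal-free anti iodo-etherification (N-iodosuccinimide, CH2Cl2, −20 °C), which should transfer the axis in the same sense to give (2E)-3-[(2S,6R,7aR)-6-hydroxy-3-iodo-4,4,7a-trimethyl-2,4,5,6,7,7a-hexahydro-1-benzofuran-2-yl]but-2-en-1-ol F2. Removal of the vinylic iodine with n-Bu3SnH and azobisisobutyronitrile in toluene at 80 °C comes back at 15.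

**Further compounds**

F1 | step 3 | (5S)-5-hydroxy-3,3,7-trimethyloct-7-enal | C=C(C)C[C@H](O)CC(C)(C)CC=O
F0 | step 8 | none | none
F2 | step 10 | (2E)-3-[(2S,6R,7aR)-6-hydroxy-3-iodo-4,4,7a-trimethyl-2,4,5,6,7,7a-hexahydro-1-benzofuran-2-yl]but-2-en-1-ol | OC/C=C(\C)[C@H]1C(I)=C2C(C)(C)C[C@@H](O)C[C@@]2(C)O1
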